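**Plan**

1. Retrosynthetic cuts, in order: (a) one acetate C–O bond of 14, back to the meso-diacetate 13; (b) the side-chain C=O, back through a C–Si bond to a C≡C group; (c) the C–H of the free ring carbinol, back to an enone C=O; (d) the ring C–C bond between the ring =CH and the CH–O carbon together with the C–OH bond at the quaternary carbon, back to the flat 3-alkynyl-4-pyranone 5 and water; (e) the ring–alkyne C–C bond, back to 3-bromo-4-pyranone 3 and tridec-1-yne 4.
2. Enabling feature: the cyclopentene carries the sequence C(OH)(acyl)–CH(O)–CH=CH–CH(O). At the enone level this is a 4,5-dioxygenated cyclopent-2-enone, the pattern formed when a 4-pyranone contracts under light. The acetate oxygen is the former pyran ring oxygen, the CH(OAc) carbon and its alkene neighbour are the two carbons that flanked it, the free CH(OH) carbon is the pyranone carbonyl carbon, and the quaternary carbon is pyranone C3, which takes up water.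
3. Forward order: bromination and Sonogashira coupling of 4H-pyran-4-one; photochemical ring contraction with hydration (builds the only ring and two stereocentres); a silicon tether from the new secondary hydroxyl to the alkyne (temporary second ring); reduction of the ketone; Tamao–Fleming oxidation to the acyl group; diacetylation; enzymatic removal of one acetate.
4. Stereochemistry: the trans-diol comes from water adding anti to the epoxide of the bicyclic oxyallyl intermediate (relative, racemic). The third centre comes from hydride addition to the convex face of the tethered cis-fused bicycle, which gives a meso triol, so both enantiomers of the photoproduct converge. The absolute configuration of all three centres comes from lipase desymmetrisation of the meso-diacetate.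

Key step: step 3

Assumption: toward meso-diacetate 13, Candida antarctica lipase B shows its usual preference for esters of secondary alcohols (fast reaction at the (R)-configured carbinol carbon when the larger substituent, here the quaternary ring carbon, has CIP priority over the medium one, here the ring CH=). This is the same spatial sense as in the enzymatic hydrolysis of cis-3,5-diacetoxycyclopentene.

**Step 1**
Reactants: 1 4H-pyran-4-one
Product: 3 3-bromo-4H-pyran-4-one, via dibromide 2 (not isolated)
Conditions: Br2 (1.0 equiv), CH2Cl2, 0 °C; then Et3N, 0 °C to rt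
Reagents that add atoms: bromine, BrBr
Why: bromine adds across the enol-ether C2=C3 bond and Et3N then removes HBr by E1cB elimination (C3–H is α to the carbonyl), the classical addition–elimination α-bromination of a vinylogous ester, with one equivalent of Br2 limiting dibromination.

**Step 2**
Reactants: 3 3-bromo-4H-pyran-4-one; 4 tridec-1-yne
Product: 5 3-(tridec-1-yn-1-yl)-4H-pyran-4-one
Conditions: PdCl2(PPh3)2 (3 mol %), CuI (5 mol %), Et3N, THF, 50 °C, argon
Reagents that add atoms: none
Why: Sonogashira coupling of an electron-poor alkenyl bromide with a terminal alkyne, run with a tertiary amine because primary or secondary amines would open the pyranone by conjugate addition.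

**Step 3**
Reactants: 5 3-(tridec-1-yn-1-yl)-4H-pyran-4-one
Product: 8 rac-(4S,5R)-4,5-dihydroxy-5-(tridec-1-yn-1-yl)cyclopent-2-en-1-one, via oxyallyl zwitterion 6 (not isolated), via epoxy enol 7 (not isolated)
Conditions: hν (254 nm, quartz), MeCN/H2O 4:1, 3 mM, 10 °C, N2, stopped at about 80% conversion
Reagents that add atoms: water, O
Why: Excitation of the cross-conjugated pyranone (π,π*) leads to bonding between the two oxygen-bearing ring carbons C2 and C6, a photochemical 4π electrocyclisation that gives the 6-oxabicyclo[3.1.0]hexenyl oxyallyl zwitterion 6; water adds to one allyl terminus and the resulting epoxy enol 7 opens the epoxide by β-elimination to the 4-hydroxy enone. The closest known reaction type is the photochemical ring contraction of 4-pyranones and 4-hydroxypyrylium cations in hydroxylic solvents to trans-4-hydroxy-5-alkoxy- or 4,5-dihydroxycyclopent-2-enones. The five-membered carbocycle is closed by the electrocyclic C2–C6 σ-bond (disrotatory in the excited state), which forms the cis-fused epoxide at the same time; the epoxide then opens, so the overall change is a six-to-five ring contraction in which the pyran oxygen stays on one end of the new bond as the secondary hydroxyl. The secondary carbinol centre arises at that bond, and the quaternary carbinol centre is set relative to it because water attacks the planar allyl cation on the face anti to the epoxide oxygen, which should give the trans-diol with the alkynyl group cis to the secondary hydroxyl; the product is racemic, which is harmless because both enantiomers later converge on meso 12. The step needs capture at the alkynyl-bearing terminus and not at the unsubstituted one: the alkynyl group concentrates positive charge on its own carbon (propargylic stabilisation) and is sterically slim, and kinetic solvent capture of unsymmetrical allyl cations favours the better stabilised terminus. High dilution suppresses [2+2] photodimerisation, and the irradiation is stopped early to limit secondary photolysis of the enone product.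

**Step 4**
Reactants: 8 rac-(4S,5R)-4,5-dihydroxy-5-(tridec-1-yn-1-yl)cyclopent-2-en-1-one
Product: 10 (3E)-3-dodecylidene-3a-hydroxy-2,2-dimethyl-3,3a-dihydro-2H-cyclopenta[d][1,2]oxasilol-4(6aH)-one (racemic cis-fused bicycle), via silyl ether 9 (not isolated)
Conditions: (HMe2Si)2NH, CH2Cl2, rt, then evaporation; Pt2[(CH2=CHSiMe2)2O]3 (0.5 mol %), THF, rt
Reagents that add atoms: 1,1,3,3-tetramethyldisilazane, C[SiH](C)N[SiH](C)C
Why: the secondary hydroxyl, which is cis to the alkynyl group, is silylated (the hindered tertiary hydroxyl should stay free) and platinum-catalysed intramolecular syn-hydrosilylation of the homopropargylic silyl ether (5-exo-dig) puts silicon on the alkyne carbon attached to the ring, the alkyne being far more reactive than the enone under these conditions.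

**Step 5**
Reactants: 10 (3E)-3-dodecylidene-3a-hydroxy-2,2-dimethyl-3,3a-dihydro-2H-cyclopenta[d][1,2]oxasilol-4(6aH)-one
Product: 11 (3E)-3-dodecylidene-2,2-dimethyl-3,3a,4,6a-tetrahydro-2H-cyclopenta[d][1,2]oxasilole-3a,4-diol (racemic; 4-OH cis to the ring Si–O oxygen, trans to the angular OH)
Conditions: i-Bu2AlH (2.5 equiv), CH2Cl2, −78 °C; aq. KNaC4H4O6 (potassium sodium tartrate); used crude
Reagents that add atoms: none
Why: 1,2-reduction of the enone in which hydride should attack the convex face of the cis-fused bicycle, opposite to the oxasilolane ring, so that the new hydroxyl ends up cis to the tethered oxygen and trans to the tertiary hydroxyl.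

**Step 6**
Reactants: 11 (3E)-3-dodecylidene-2,2-dimethyl-3,3a,4,6a-tetrahydro-2H-cyclopenta[d][1,2]oxasilole-3a,4-diol
Product: 12 meso-1-(1,2,5-trihydroxycyclopent-3-en-1-yl)tridecan-1-one, (2R,5S), both secondary hydroxyls cis to the acyl group and trans to the tertiary hydroxyl
Conditions: 30% aq. H2O2, KF, KHCO3, THF/MeOH 1:1, rt
Reagents that add atoms: hydrogen peroxide, OO
Why: Tamao–Fleming oxidation of the alkenyl(alkoxy)silane replaces C–Si by C–O with retention, the enol tautomerises to the ketone at the carbon attached to the ring and the tethered hydroxyl is freed, while no stereocentre is touched and the product is meso.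

**Step 7**
Reactants: 12 meso-1-(1,2,5-trihydroxycyclopent-3-en-1-yl)tridecan-1-one
Product: 13 meso-(1R,3S)-2-hydroxy-2-tridecanoylcyclopent-4-ene-1,3-diyl diacetate
Conditions: Ac2O (2.2 equiv), pyridine, DMAP (cat.), CH2Cl2, 0 °C
Reagents that add atoms: acetic anhydride, CC(=O)OC(C)=O
Why: DMAP-catalysed acetylation of the two equivalent secondary allylic hydroxyls, the tertiary α-ketol hydroxyl being too hindered to react under these mild conditions.

**Step 8**
Reactants: 13 meso-(1R,3S)-2-hydroxy-2-tridecanoylcyclopent-4-ene-1,3-diyl diacetate
Product: 14 (1S,4R,5S)-4,5-dihydroxy-5-tridecanoylcyclopent-2-en-1-yl acetate (target)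
Conditions: immobilised Candida antarctica lipase B, n-BuOH (5 equiv), t-BuOMe, 30 °C, neutral work-up
Reagents that add atoms: none
Why: lipase-catalysed desymmetrising alcoholysis of a meso cyclopent-4-ene-1,3-diyl diacetate should remove the acetate on the (R)-configured carbinol carbon and keep the one on the (S)-configured carbon, which fixes the absolute configuration of all three stereocentres at once; base is avoided to prevent 1,3-acetyl migration.

**Compound list**

1 | 4H-pyran-4-one | O=C1C=COC=C1 | starting material
2 | trans-2,3-dibromo-2,3-dihydro-4H-pyran-4-one (racemic, one enantiomer drawn) | O=C1C=CO[C@H](Br)[C@H]1Br | intermediate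
3 | 3-bromo-4H-pyran-4-one | O=C1C=COC=C1Br | intermediate
4 | tridec-1-yne | CCCCCCCCCCCC#C | starting material
5 | 3-(tridec-1-yn-1-yl)-4H-pyran-4-one | CCCCCCCCCCCC#CC1=COC=CC1=O | intermediate
6 | 3-oxido-2-(tridec-1-yn-1-yl)-6-oxabicyclo[3.1.0]hex-3-en-2-ylium, oxyallyl zwitterion (racemic, one enantiomer drawn) | CCCCCCCCCCCC#C[C+]1C([O-])=C[C@@H]2O[C@H]12 | intermediate
7 | 2-(tridec-1-yn-1-yl)-6-oxabicyclo[3.1.0]hex-3-ene-2,3-diol, epoxy enol with 2-OH anti to the epoxide oxygen (racemic, one enantiomer drawn) | CCCCCCCCCCCC#C[C@]1(O)C(O)=C[C@@H]2O[C@H]12 | intermediate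
8 | rac-(4S,5R)-4,5-dihydroxy-5-(tridec-1-yn-1-yl)cyclopent-2-en-1-one, trans-diol (one enantiomer drawn) | CCCCCCCCCCCC#C[C@]1(O)C(=O)C=C[C@@H]1O | intermediate
9 | rac-(4S,5R)-4-[(dimethylsilyl)oxy]-5-hydroxy-5-(tridec-1-yn-1-yl)cyclopent-2-en-1-one (one enantiomer drawn) | CCCCCCCCCCCC#C[C@]1(O)C(=O)C=C[C@@H]1O[SiH](C)C | intermediate
10 | (3E)-3-dodecylidene-3a-hydroxy-2,2-dimethyl-3,3a-dihydro-2H-cyclopenta[d][1,2]oxasilol-4(6aH)-one, cis-fused (racemic, one enantiomer drawn) | CCCCCCCCCCC/C=C1/[Si](C)(C)O[C@H]2C=CC(=O)[C@@]12O | intermediate
11 | (3E)-3-dodecylidene-2,2-dimethyl-3,3a,4,6a-tetrahydro-2H-cyclopenta[d][1,2]oxasilole-3a,4-diol, cis-fused, 4-OH cis to ring oxygen (racemic, one enantiomer drawn) | CCCCCCCCCCC/C=C1/[Si](C)(C)O[C@H]2C=C[C@@H](O)[C@@]12O | intermediate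
12 | meso-1-[(2R,5S)-1,2,5-trihydroxycyclopent-3-en-1-yl]tridecan-1-one, secondary OH groups cis to acyl, trans to tertiary OH | CCCCCCCCCCCCC(=O)[C@]1(O)[C@H](O)C=C[C@@H]1O | intermediate
13 | meso-(1R,3S)-2-hydroxy-2-tridecanoylcyclopent-4-ene-1,3-diyl diacetate, acetoxy groups cis to acyl, trans to tertiary OH | CCCCCCCCCCCCC(=O)[C@]1(O)[C@H](OC(C)=O)C=C[C@@H]1OC(C)=O | intermediate
14 | (1S,4R,5S)-4,5-dihydroxy-5-tridecanoylcyclopent-2-en-1-yl acetate | CCCCCCCCCCCCC(=O)[C@]1(O)[C@H](O)C=C[C@@H]1OC(C)=O | target

**Step count and risks**

Total step count: 8. Longest linear sequence: 8 steps (1 to 14); tridec-1-yne 4 enters in step 2.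

Steps most likely to fail:

1. Step 3. Water may add to the unsubstituted terminus of the oxyallyl cation or to the remote alkyne carbon instead of the alkynyl-bearing ring carbon. The extended enynone chromophore may also divert the excited state into dimerisation, or the enone product may be consumed by secondary photolysis. The fallback builds the same cyclopentenone by ground-state chemistry; it sets out from 4 and commercial furan-2-carbaldehyde and comes back at 8. Lithiated 4 (n-BuLi, THF, −78 °C) adds to furan-2-carbaldehyde to give racemic 1-(furan-2-yl)tetradec-2-yn-1-ol F1. Achmatowicz oxidation (NBS, NaHCO3, THF/H2O, 0 °C) gives 6-hydroxy-2-(tridec-1-yn-1-yl)-2H-pyran-3(6H)-one F2. Et3N in MeCN at rt should open the lactol to the (Z)-4-oxo-enal, enolise the propargylic carbinol carbon and close the five-membered ring by intramolecular aldol addition to the aldehyde. The aldol is reversible, so the trans-diol 8 is expected to predominate and would be separated from any cis isomer.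

2. Step 4. The Si–H/platinum system may hydrosilylate or reduce the enone in competition with the alkyne, and the strained Si–O ring may be cleaved before the reduction, which would remove the facial bias needed in step 5. The fallback reduces the ketone before the tether is made; it sets out from 8 and comes back at 12. Luche reduction of 8 (NaBH4, CeCl3·7H2O, MeOH, −78 °C), in which hydride should add anti to the 4-hydroxyl as in other 4-oxygenated cyclopentenones, gives meso-(1R,3S)-2-(tridec-1-yn-1-yl)cyclopent-4-ene-1,2,3-triol F3. Both secondary hydroxyls are silylated with (HMe2Si)2NH to the bis(dimethylsilyl) ether F4. Cyclisation through either of the two equivalent Si–H groups (Pt2[(CH2=CHSiMe2)2O]3, THF, rt) gives the racemic (3E)-3-dodecylidene-4-[(dimethylsilyl)oxy]-2,2-dimethyl-3,3a,4,6a-tetrahydro-2H-cyclopenta[d][1,2]oxasilol-3a-ol F5. Tamao–Fleming oxidation (H2O2, KF, KHCO3, THF/MeOH) then gives 12.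

3. Step 8. The enzyme may accept the hindered diacetate (acetoxy carbons flanked by a quaternary carbon) only sluggishly or with poor discrimination between the two enantiotopic acetates, and the mono-acetate may lose optical purity by 1,3-acetyl migration or over-deacetylation. The fallback replaces the enzymatic deacylation by a non-enzymatic acylation; it sets out from 12 and comes back at 14. The meso triol ketone 12 is mono-acetylated directly with Ac2O and i-Pr2NEt in CHCl3 at 0 °C under a chiral isothiourea acyl-transfer catalyst (benzotetramisole), a catalyst class that discriminates secondary allylic alcohols. The catalyst enantiomer used is the one that acetylates the (S)-configured carbinol carbon, to be identified in a test run.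

**Further compounds**

F1 | step 3 | 1-(furan-2-yl)tetradec-2-yn-1-ol (racemic) | CCCCCCCCCCCC#CC(O)c1ccco1
F2 | step 3 | 6-hydroxy-2-(tridec-1-yn-1-yl)-2H-pyran-3(6H)-one (racemic, mixture of diastereomers) | CCCCCCCCCCCC#CC1OC(O)C=CC1=O
F3 | step 4 | meso-(1R,3S)-2-(tridec-1-yn-1-yl)cyclopent-4-ene-1,2,3-triol, secondary OH groups cis to alkynyl | CCCCCCCCCCCC#C[C@]1(O)[C@H](O)C=C[C@@H]1O
F4 | step 4 | meso-(1R,3S)-1,3-bis[(dimethylsilyl)oxy]-2-(tridec-1-yn-1-yl)cyclopent-4-en-2-ol | CCCCCCCCCCCC#C[C@]1(O)[C@H](O[SiH](C)C)C=C[C@@H]1O[SiH](C)C
F5 | step 4 | (3E)-3-dodecylidene-4-[(dimethylsilyl)oxy]-2,2-dimethyl-3,3a,4,6a-tetrahydro-2H-cyclopenta[d][1,2]oxasilol-3a-ol (racemic, one enantiomer drawn) | CCCCCCCCCCC/C=C1/[Si](C)(C)O[C@H]2C=C[C@@H](O[SiH](C)C)[C@@]12O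
F0 | step 8 | none | none
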